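## Assumptions
- The target has no stereocentres. It has only five E-trisubstituted alkenes plus the terminal Me2C=CH unit, so "single enantiomer" is trivially met. All E geometry comes from the Julia–Johnson steps.
- Thermal Diels–Alder of toluquinone with (E)-piperylene is assumed to give mainly the required 8-methyl regioisomer, with the minor isomer removed by chromatography.
- N-Hydroxyphthalimide is an activating reagent only. Its phthalimide is lost as phthalimide in the last step.

## Retrosynthetic overview
1. Disconnect the quinone C3–C1′ bond. An all-E hexaprenyl (C30) allylic radical adds to 2,8-dimethyl-1,4-naphthoquinone. The radical comes from β-scission of the primary homoallylic alkoxy radical of an N-alkoxyphthalimide, which expels CH2O.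
2. That N-alkoxyphthalimide comes from the C31 (all-E) homoallylic bromide. Five rounds of Grignard addition to cyclopropyl methyl ketone and Julia–Johnson cyclopropylcarbinyl→homoallyl bromide rearrangement build it from 5-bromo-2-methylpent-2-ene. Each round adds one C5 unit and one E-trisubstituted alkene.
3. The quinone comes from Diels–Alder reaction of toluquinone (from o-cresol) with (E)-piperylene, then dehydrogenation. This is the only carbocycle constructed. The cyclopropanes are transient and are opened in the Julia steps.

## Route

**Step 1**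
Reactants: **1** o-cresol
Product: **2** 2-methyl-1,4-benzoquinone (toluquinone)
Conditions: Fremy's salt (2.2 equiv), KH2PO4 buffer, acetone/H2O, 0→25 °C
Reagents that add atoms: water, O
Why: Teuber oxidation of a phenol with a free para position gives the p-quinone directly, and no stereochemistry is involved.

**Step 2**
Reactants: **2** 2-methyl-1,4-benzoquinone; **3** (E)-penta-1,3-diene
Product: **4** cis-2,8-dimethyl-4a,5,8,8a-tetrahydro-1,4-naphthoquinone (racemic)
Conditions: PhMe, 80 °C, sealed tube, 3 equiv diene
Reagents that add atoms: none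
Why: Diels–Alder reaction occurs at the unsubstituted quinone C=C, which is activated by the more electron-poor C1 carbonyl. The methyl on C2 donates into the C4 carbonyl and so deactivates it. The unsubstituted CH2 terminus of the diene bonds to the β-carbon (C4a), and the methyl-bearing diene carbon ends next to C8a. The endo transition state gives the cis ring fusion, and all three sp3 centres of the adduct are destroyed in step 3.

**Step 3**
Reactants: **4**
Product: **5** 2,8-dimethyl-1,4-naphthoquinone
Conditions: DDQ (2.5 equiv), cat. p-TsOH, 1,4-dioxane, 100 °C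
Reagents that add atoms: none (DDQ only removes H)
Why: Acid-catalysed double enolisation gives 5,8-dihydronaphthalene-1,4-diol. DDQ oxidises this to the 5,8-dihydroquinone and then dehydrogenates the doubly allylic 1,4-diene to the aromatic ring, which is dehydrogenative aromatisation.

**Step 4**
Reactants: **6** 5-bromo-2-methylpent-2-ene; **7** cyclopropyl methyl ketone
Product: **8** 2-cyclopropyl-6-methylhept-5-en-2-ol (racemic)
Conditions: Mg, THF, 40 °C; then CeCl3, **7**, −20 °C→rt; aq. NH4Cl
Reagents that add atoms: none
Why: Homoallylic Grignard reagents do not ring-close. Ce(III) suppresses enolisation of the ketone, so 1,2-addition gives the tertiary cyclopropylcarbinol (Grignard addition). Its carbinol stereocentre is destroyed in the next step.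

**Step 5**
Reactants: **8**
Product: **9** (3E)-1-bromo-4,8-dimethylnona-3,7-diene (C11)
Conditions: 48% aq. HBr, ZnBr2, CH2Cl2, 0 °C, 15 min
Reagents that add atoms: hydrogen bromide, Br
Why: Julia–Johnson cyclopropylcarbinyl→homoallyl rearrangement. The tertiary cyclopropylcarbinyl cation opens through the conformer with the larger chain anti to the ring CH2, and bromide traps the primary terminus. This sets the new trisubstituted alkene E.

**Step 6**
Reactants: **9**; **7**
Product: **10** (5E)-2-cyclopropyl-6,10-dimethylundeca-5,9-dien-2-ol (C16, racemic)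
Conditions: Mg, THF, 40 °C; then CeCl3, **7**, −20 °C→rt; aq. NH4Cl
Reagents that add atoms: none
Why: Grignard addition adds one C5 unit and leaves the existing E-alkene and the Me2C=CH alkene untouched.

**Step 7**
Reactants: **10**
Product: **11** (3E,7E)-1-bromo-4,8,12-trimethyltrideca-3,7,11-triene (C16)
Conditions: 48% aq. HBr, ZnBr2, CH2Cl2, 0 °C, 15 min
Reagents that add atoms: hydrogen bromide, Br
Why: Julia–Johnson rearrangement sets the second E-alkene in the same way as step 5.

**Step 8**
Reactants: **11**; **7**
Product: **12** (5E,9E)-2-cyclopropyl-6,10,14-trimethylpentadeca-5,9,13-trien-2-ol (C21, racemic)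
Conditions: Mg, THF, 40 °C; then CeCl3, **7**, −20 °C→rt; aq. NH4Cl
Reagents that add atoms: none
Why: Grignard addition, as in step 6.

**Step 9**
Reactants: **12**
Product: **13** (3E,7E,11E)-1-bromo-4,8,12,16-tetramethylheptadeca-3,7,11,15-tetraene (C21)
Conditions: 48% aq. HBr, ZnBr2, CH2Cl2, 0 °C, 15 min
Reagents that add atoms: hydrogen bromide, Br
Why: Julia–Johnson rearrangement sets the third E-alkene.

**Step 10**
Reactants: **13**; **7**
Product: **14** (5E,9E,13E)-2-cyclopropyl-6,10,14,18-tetramethylnonadeca-5,9,13,17-tetraen-2-ol (C26, racemic)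
Conditions: Mg, THF, 40 °C; then CeCl3, **7**, −20 °C→rt; aq. NH4Cl
Reagents that add atoms: none
Why: Grignard addition, as in step 6.

**Step 11**
Reactants: **14**
Product: **15** (3E,7E,11E,15E)-1-bromo-4,8,12,16,20-pentamethylhenicosa-3,7,11,15,19-pentaene (C26)
Conditions: 48% aq. HBr, ZnBr2, CH2Cl2, 0 °C, 15 min
Reagents that add atoms: hydrogen bromide, Br
Why: Julia–Johnson rearrangement sets the fourth E-alkene.

**Step 12**
Reactants: **15**; **7**
Product: **16** (5E,9E,13E,17E)-2-cyclopropyl-6,10,14,18,22-pentamethyltricosa-5,9,13,17,21-pentaen-2-ol (C31, racemic)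
Conditions: Mg, THF, 40 °C; then CeCl3, **7**, −20 °C→rt; aq. NH4Cl
Reagents that add atoms: none
Why: Grignard addition, as in step 6.

**Step 13**
Reactants: **16**
Product: **17** (3E,7E,11E,15E,19E)-1-bromo-4,8,12,16,20,24-hexamethylpentacosa-3,7,11,15,19,23-hexaene (C31)
Conditions: 48% aq. HBr, ZnBr2, CH2Cl2, 0 °C, 15 min; AgNO3-silica chromatography
Reagents that add atoms: hydrogen bromide, Br
Why: The last Julia–Johnson rearrangement sets the fifth E-alkene, so all stereochemistry of the chain is now fixed. Argentation chromatography removes any Z-containing isomers.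

**Step 14**
Reactants: **17**
Product: **18** 2-[(3E,7E,11E,15E,19E)-4,8,12,16,20,24-hexamethylpentacosa-3,7,11,15,19,23-hexaen-1-yloxy]isoindoline-1,3-dione
Conditions: N-hydroxyphthalimide (1.2 equiv), Et3N (2 equiv), DMF, 50 °C
Reagents that add atoms: N-hydroxyphthalimide, O=C1c2ccccc2C(=O)N1O
Why: SN2 O-alkylation of the acidic N–OH at the primary bromide installs the alkoxy-radical precursor and leaves the alkenes untouched.

**Step 15**
Reactants: **18**; **5** 2,8-dimethyl-1,4-naphthoquinone
Product: **19** 2,8-dimethyl-3-[(2E,6E,10E,14E,18E)-3,7,11,15,19,23-hexamethyltetracosa-2,6,10,14,18,22-hexaen-1-yl]-1,4-naphthoquinone (target, C42H58O2)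
Conditions: Ir(ppy)3 (1 mol%), **5** (2 equiv), MeCN/PhCF3 1:1 (0.02 M), blue LEDs, 25 °C, N2
Reagents that add atoms: none
Why: Proposed new method: excited Ir(ppy)3 reduces the N–O bond of **18**, giving phthalimide anion and the primary alkoxy radical •O–CH2CH2–CH=C(Me)R.
- β-Scission expels CH2=O and gives the allylic radical •CH2–CH=C(Me)R, which is favourable because of allyl stabilisation. It outcompetes 1,6-HAT and 5-endo cyclisation because the C4 alkene carbon carries no H, so 1,5-HAT is not available.
- The allyl radical adds through its unhindered primary terminus to C3, the only unsubstituted quinone carbon of **5**. The tertiary terminus is too hindered to compete.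
- The E geometry is retained because trapping is much faster than rotation about the allyl radical (barrier about 15 kcal/mol).
- The adduct radical is deprotonated at C3–H by phthalimide anion to give the naphthosemiquinone radical anion. Ir(IV) oxidises this to the quinone and regenerates Ir(III), so the sequence is redox-neutral.
- Mass balance: **18** + **5** → **19** + CH2O + phthalimide.
- It is closest to photoredox alkoxy-radical β-scission combined with Giese/Minisci-type alkylation of quinones.

## Compound list
1 | o-cresol | Cc1ccccc1O | starting material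
2 | 2-methyl-1,4-benzoquinone | CC1=CC(=O)C=CC1=O | intermediate
3 | (E)-penta-1,3-diene | C/C=C/C=C | starting material
4 | cis-2,8-dimethyl-4a,5,8,8a-tetrahydro-1,4-naphthoquinone (racemic) | CC1=CC(=O)C2CC=CC(C)C2C1=O | intermediate
5 | 2,8-dimethyl-1,4-naphthoquinone | CC1=CC(=O)c2cccc(C)c2C1=O | intermediate
6 | 5-bromo-2-methylpent-2-ene | CC(C)=CCCBr | starting material
7 | cyclopropyl methyl ketone | CC(=O)C1CC1 | starting material
8 | 2-cyclopropyl-6-methylhept-5-en-2-ol (racemic) | CC(C)=CCCC(C)(O)C1CC1 | intermediate
9 | (3E)-1-bromo-4,8-dimethylnona-3,7-diene (C11) | CC(C)=CCC/C(C)=C/CCBr | intermediate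
10 | (5E)-2-cyclopropyl-6,10-dimethylundeca-5,9-dien-2-ol (C16, racemic) | CC(C)=CCC/C(C)=C/CCC(C)(O)C1CC1 | intermediate
11 | (3E,7E)-1-bromo-4,8,12-trimethyltrideca-3,7,11-triene (C16) | CC(C)=CCC/C(C)=C/CC/C(C)=C/CCBr | intermediate
12 | (5E,9E)-2-cyclopropyl-6,10,14-trimethylpentadeca-5,9,13-trien-2-ol (C21, racemic) | CC(C)=CCC/C(C)=C/CC/C(C)=C/CCC(C)(O)C1CC1 | intermediate
13 | (3E,7E,11E)-1-bromo-4,8,12,16-tetramethylheptadeca-3,7,11,15-tetraene (C21) | CC(C)=CCC/C(C)=C/CC/C(C)=C/CC/C(C)=C/CCBr | intermediate
14 | (5E,9E,13E)-2-cyclopropyl-6,10,14,18-tetramethylnonadeca-5,9,13,17-tetraen-2-ol (C26, racemic) | CC(C)=CCC/C(C)=C/CC/C(C)=C/CC/C(C)=C/CCC(C)(O)C1CC1 | intermediate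
15 | (3E,7E,11E,15E)-1-bromo-4,8,12,16,20-pentamethylhenicosa-3,7,11,15,19-pentaene (C26) | CC(C)=CCC/C(C)=C/CC/C(C)=C/CC/C(C)=C/CC/C(C)=C/CCBr | intermediate
16 | (5E,9E,13E,17E)-2-cyclopropyl-6,10,14,18,22-pentamethyltricosa-5,9,13,17,21-pentaen-2-ol (C31, racemic) | CC(C)=CCC/C(C)=C/CC/C(C)=C/CC/C(C)=C/CC/C(C)=C/CCC(C)(O)C1CC1 | intermediate
17 | (3E,7E,11E,15E,19E)-1-bromo-4,8,12,16,20,24-hexamethylpentacosa-3,7,11,15,19,23-hexaene (C31) | CC(C)=CCC/C(C)=C/CC/C(C)=C/CC/C(C)=C/CC/C(C)=C/CC/C(C)=C/CCBr | intermediate
18 | N-alkoxyphthalimide of the C31 homoallylic alcohol | CC(C)=CCC/C(C)=C/CC/C(C)=C/CC/C(C)=C/CC/C(C)=C/CC/C(C)=C/CCON1C(=O)c2ccccc2C1=O | intermediate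
19 | 2,8-dimethyl-3-hexaprenyl-1,4-naphthoquinone | CC(C)=CCC/C(C)=C/CC/C(C)=C/CC/C(C)=C/CC/C(C)=C/CC/C(C)=C/CC1=C(C)C(=O)c2c(C)cccc2C1=O | target

Note on the SMILES: the chain SMILES of **17**, **18** and **19** contain 5, 5 and 5 "/C(C)=C/" alkene units respectively, plus the terminal Me2C=CH. These are built by chunk addition as: CC(C)=CCC + four "/C(C)=C/CC" units + the terminal unit.

**Total steps:** 15. **Longest linear sequence:** 12 steps (6 → 8 → 9 → … → 17 → 18 → 19; steps 4–15). The quinone branch (steps 1–3) runs in parallel.

## Three steps most likely to fail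
1. **Step 15 (radical deconstructive allylation).** The quinone can quench the excited photocatalyst, and the primary alkoxy radical may undergo competing HAT or cyclisation.
   - Fallback: convert **17** to the primary alcohol and then to the β,γ-unsaturated acid (TEMPO/BAIB). Make its NHPI ester and use decarboxylative photoredox alkylation of **5**. This changes the radical precursor and the bond-cleaving mode.
2. **Steps 5, 7, 9, 11, 13 (Julia–Johnson).** E/Z selectivity at each alkene is only about 90:10, and aqueous HBr may hydrobrominate or cyclise the polyene.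
   - Fallback: build the chain by iterative Biellmann-type allylic sulfone alkylation with E-defined C5 blocks and Pd/LiBHEt3 desulfonylation. Then couple the resulting hexaprenyl allylic bromide to the hydroquinone of **5** by BF3-mediated allylation and oxidise with Ag2O. This gives the allylic halide directly, so no carbon deletion is needed.
3. **Steps 2–3 (Diels–Alder regiochemistry and aromatisation).** The 2-methyl group is only a weak director, so regioisomer mixtures are possible, and DDQ dehydrogenation may stall at the 5,8-dihydroquinone.
   - Fallback: Hauser–Kraus annulation of 4-methyl-3-(phenylsulfonyl)phthalide with methyl crotonate. This gives the 2,8-dimethyl pattern regiospecifically as the 3-carbomethoxy hydroquinone. Saponification, decarboxylation and oxidation then give **5**.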